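**Strategy.** The cyclohexane ring (C5–C10, elemanolide numbering) is divided into two three-carbon units. C10–C5–C6 is a 1,3-dielectrophile: an aldehyde at C6 and a tertiary allylic carbonate at C10. C7–C8–C9 is the dianion of an itaconate-derived β-keto ester, whose C8 ketone makes C7 and C9 nucleophilic and which already holds the α-methylene acid of the lactone ring. One pot joins C6–C7 by aldol addition and lactonisation and C9–C10 by palladium-catalysed 6-exo allylic alkylation. The step exploits the quaternary C10 that bears vinyl and methyl: both C10 epimers of the carbonate converge through one π-allyl complex. Decarboxylation, reduction, inverting acylation at C8 and allylic oxidation follow.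

Key step: step 10

Remark: locants follow elemanolide numbering (ring C5–C6–C7–C8–C9–C10; vinyl C1=C2 and methyl C14 on C10; C4(=C3H2)–C15 on C5; lactone carbonyl C12 and C11=C13H2 on C7, lactone oxygen on C6); α/β are used as in the target, where H-5 is α, H-6 β, H-7 α, H-8 β and the C10 methyl β; (S)-glyceraldehyde acetonide 20 is taken as a commercial material.

**Step 1**
Reactants: 1 (E)-but-2-en-1-ol
Product: 2 [(2S,3S)-3-methyloxiran-2-yl]methanol
Conditions: Ti(OiPr)4 (5 mol%), L-(+)-diisopropyl tartrate (6 mol%), tBuOOH, 4 Å MS, CH2Cl2, −20 °C, non-aqueous work-up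
Reagents that add atoms: tert-butyl hydroperoxide, CC(C)(C)OO
Why: Sharpless asymmetric epoxidation of an E allylic alcohol, in which the L-(+)-tartrate ligand should deliver oxygen to the face that gives the (2S,3S)-epoxide and so fixes the later C5 centre.

**Step 2**
Reactants: 2 [(2S,3S)-3-methyloxiran-2-yl]methanol
Product: 3 (2R,3S)-2-(prop-1-en-2-yl)butane-1,3-diol
Conditions: isopropenylMgBr (3 equiv), CuI (10 mol%), THF, −30 to 0 °C; NaIO4 work-up
Reagents that add atoms: isopropenylmagnesium bromide, C=C(C)[Mg]Br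
Why: Copper-catalysed SN2 opening of the trans-2,3-epoxy alcohol at C2 with inversion, the usual regiochemistry of organocopper reagents with such epoxides, should set the isopropenyl-bearing centre (later C5), and periodate removes the minor 1,2-diol from attack at C3.

**Step 3**
Reactants: 3 (2R,3S)-2-(prop-1-en-2-yl)butane-1,3-diol
Product: 4 (2S,3R)-4-[(tert-butyldimethylsilyl)oxy]-3-(prop-1-en-2-yl)butan-2-ol
Conditions: TBSCl (1.05 equiv), imidazole, CH2Cl2, 0 °C
Reagents that add atoms: tert-butyldimethylsilyl chloride, CC(C)(C)[Si](C)(C)Cl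
Why: Silyl ether formation is expected at the unhindered primary hydroxyl in preference to the secondary one.

**Step 4**
Reactants: 4 (2S,3R)-4-[(tert-butyldimethylsilyl)oxy]-3-(prop-1-en-2-yl)butan-2-ol
Product: 5 (3R)-4-[(tert-butyldimethylsilyl)oxy]-3-(prop-1-en-2-yl)butan-2-one
Conditions: Dess–Martin periodinane, NaHCO3, CH2Cl2, 0 °C to rt
Reagents that add atoms: none
Why: Dess–Martin oxidation under buffered conditions should give the methyl ketone without epimerising or conjugating the adjacent allylic centre.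

**Step 5**
Reactants: 5 (3R)-4-[(tert-butyldimethylsilyl)oxy]-3-(prop-1-en-2-yl)butan-2-one
Product: 7 methyl (3RS,4R)-5-[(tert-butyldimethylsilyl)oxy]-3-methyl-4-(prop-1-en-2-yl)pent-1-en-3-yl carbonate, via bromomagnesium alkoxide 6 (not isolated)
Conditions: CH2=CHMgBr, CeCl3, THF, −78 °C; then ClCO2Me, −78 to 0 °C
Reagents that add atoms: vinylmagnesium bromide, C=C[Mg]Br; methyl chloroformate, COC(=O)Cl
Why: Cerium-modified Grignard 1,2-addition suppresses enolisation of the ketone and the tertiary alkoxide is acylated in the flask; the new C10 carbinol centre is left as an epimeric mixture on purpose because step 10 erases it.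

**Step 6**
Reactants: 7 methyl (3RS,4R)-5-[(tert-butyldimethylsilyl)oxy]-3-methyl-4-(prop-1-en-2-yl)pent-1-en-3-yl carbonate
Product: 8 methyl (3RS,4R)-5-hydroxy-3-methyl-4-(prop-1-en-2-yl)pent-1-en-3-yl carbonate
Conditions: HF·pyridine, pyridine, THF, 0 °C to rt
Reagents that add atoms: none
Why: Fluoride cleavage of the primary silyl ether under buffered conditions should leave the tertiary allylic carbonate intact.

**Step 7**
Reactants: 8 methyl (3RS,4R)-5-hydroxy-3-methyl-4-(prop-1-en-2-yl)pent-1-en-3-yl carbonate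
Product: 9 methyl (3RS,4S)-3-methyl-5-oxo-4-(prop-1-en-2-yl)pent-1-en-3-yl carbonate
Conditions: Dess–Martin periodinane, NaHCO3, CH2Cl2, 0 °C; used crude at once
Reagents that add atoms: none
Why: Dess–Martin oxidation gives the β,γ-unsaturated aldehyde under neutral conditions, and immediate use should avoid β-elimination of the carbonate and loss of the C5 configuration.

**Step 8**
Reactants: 10 dimethyl 2-methylidenebutanedioate (dimethyl itaconate)
Product: 11 3-(methoxycarbonyl)but-3-enoic acid
Conditions: LiOH·H2O (1.0 equiv), THF/H2O, 0 °C; then 1 M HCl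
Reagents that add atoms: lithium hydroxide, [Li+].[OH-]
Why: Ester saponification is expected at the unhindered saturated ester in preference to the conjugated, α-branched acrylate ester.

**Step 9**
Reactants: 11 3-(methoxycarbonyl)but-3-enoic acid
Product: 12 1-tert-butyl 6-methyl 5-methylidene-3-oxohexanedioate
Conditions: CDI, THF, 0 °C to rt; then mono-tert-butyl malonate, MgCl2, Et3N, MeCN, rt; aq. citric acid
Reagents that add atoms: 3-tert-butoxy-3-oxopropanoic acid (mono-tert-butyl malonate), CC(C)(C)OC(=O)CC(=O)O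
Why: Decarboxylative Claisen-type C-acylation of a magnesium malonate half-ester by the acyl imidazolide builds the β-keto ester under near-neutral conditions that should not move the exocyclic double bond into conjugation.

**Step 10**
Reactants: 12 1-tert-butyl 6-methyl 5-methylidene-3-oxohexanedioate; 9 methyl (3RS,4S)-3-methyl-5-oxo-4-(prop-1-en-2-yl)pent-1-en-3-yl carbonate
Product: 16 tert-butyl 8-oxoelema-1,3,11(13)-trien-12,6α-olide-9-carboxylate (H-5α/H-6β/H-7α/10β-methyl; C9 as epimers or enol), via dilithium dianion 13 (not isolated), via lithium enolate lactone 14 (not isolated), via silyl enol ether 15 (not isolated)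
Conditions: LDA (2.1 equiv, commercial solution), THF, −78 to −40 °C; 9, −78 to 0 °C; TMSCl (2.2 equiv), 0 °C; Pd(PPh3)4 (5 mol%), 40 °C; aq. NH4Cl
Reagents that add atoms: none
Why: A one-pot formal [3+3] annulation that combines known reaction types: the allylic C7 carbanion of β-keto ester dianion 13 adds to aldehyde 9 (aldol addition) and the lithium alkoxide closes the α-methylene-γ-butyrolactone by acyl substitution at the acrylate ester (5-exo-trig), after which TMSCl traps methoxide and turns the remaining enolate into silyl enol ether 15, whose C9 is allylated by the π-allylpalladium complex formed from the tertiary allylic carbonate (Tsuji–Trost reaction, 6-exo-trig closure of the cyclohexane ring). The closest precedents are the aldol–lactonisation of itaconate dienolates with aldehydes and the neutral palladium-catalysed allylation of silyl enol ethers by allyl carbonates. C6 should follow Felkin–Anh addition anti to the fully substituted C10 group on the C5 stereocentre, and C7 a Zimmerman–Traxler chair of the Z enolate, helped by reversibility of the aldolate and faster closure of the trans-lactone. C10 is set in the ring closure: both C10 epimers of 9 give interconverting π-allyl complexes (π–σ–π), and a chair transition state that keeps the trans-fused lactone, the C5 isopropenyl group and the palladium-bound vinyl unit equatorial places the methyl group axial (10β). Only attack at the more substituted allyl terminus gives a six- instead of an eight-membered ring, so the quaternary centre is enforced by ring size. The step needs addition of the dianion to the aldehyde to outrun deprotonation at C5 and attack at the carbonate (−78 °C, most electrophilic carbonyl) and C- over O-allylation, which the soft enol ether/π-allyl pairing and the reversibility of O-allylation should secure.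

**Step 11**
Reactants: 16 tert-butyl 8-oxoelema-1,3,11(13)-trien-12,6α-olide-9-carboxylate
Product: 18 8-oxoelema-1,3,11(13)-trien-12,6α-olide (H-5α/H-6β/H-7α/10β-methyl), via β-keto acid 17 (not isolated)
Conditions: TMSOTf, 2,6-lutidine, CH2Cl2, 0 °C; aq. citric acid; then toluene, 50 °C
Reagents that add atoms: none
Why: Silyl triflate cleavage of the tert-butyl ester and thermal decarboxylation of the β-keto acid touch no ring stereocentre, and the non-protic conditions should spare the isopropenyl group and the exocyclic methylene.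

**Step 12**
Reactants: 18 8-oxoelema-1,3,11(13)-trien-12,6α-olide
Product: 19 8β-hydroxyelema-1,3,11(13)-trien-12,6α-olide (axial alcohol)
Conditions: LiAlH(OtBu)3, THF, −78 to −30 °C; AcOH quench at −78 °C
Reagents that add atoms: none
Why: Hydride reduction of the cyclohexanone: the axial 10β-methyl group blocks the axial trajectory, so the bulky alkoxyaluminium hydride should attack equatorially and give the axial 8β-alcohol, while lactone and acrylate units are not reduced at low temperature.

**Step 13**
Reactants: 20 (4S)-2,2-dimethyl-1,3-dioxolane-4-carbaldehyde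
Product: 21 (4R)-4-ethynyl-2,2-dimethyl-1,3-dioxolane
Conditions: dimethyl (1-diazo-2-oxopropyl)phosphonate, K2CO3, MeOH, 0 °C to rt
Reagents that add atoms: dimethyl (1-diazo-2-oxopropyl)phosphonate, CC(=O)C(=[N+]=[N-])P(=O)(OC)OC
Why: Ohira–Bestmann homologation converts the aldehyde into the terminal alkyne, and the acetal stereocentre should survive the mildly basic conditions.

**Step 14**
Reactants: 21 (4R)-4-ethynyl-2,2-dimethyl-1,3-dioxolane
Product: 22 methyl 2-[(4R)-2,2-dimethyl-1,3-dioxolan-4-yl]prop-2-enoate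
Conditions: Pd(OAc)2 (1 mol%), 2-(diphenylphosphino)pyridine (4 mol%), MsOH (4 mol%), CO (10 bar), MeOH, 45 °C
Reagents that add atoms: carbon monoxide, [C-]#[O+]; methanol, CO
Why: Palladium-catalysed Markovnikov methoxycarbonylation of the terminal alkyne with a pyridylphosphine and a sulfonic acid should give the 2-substituted acrylate without involving the stereocentre.

**Step 15**
Reactants: 22 methyl 2-[(4R)-2,2-dimethyl-1,3-dioxolan-4-yl]prop-2-enoate
Product: 23 2-[(4R)-2,2-dimethyl-1,3-dioxolan-4-yl]prop-2-enoic acid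
Conditions: LiOH·H2O, THF/H2O, 0 °C; then 1 M HCl to pH 4 at 0 °C
Reagents that add atoms: lithium hydroxide, [Li+].[OH-]
Why: Ester saponification followed by brief cold acidification should keep the acetonide.

**Step 16**
Reactants: 19 8β-hydroxyelema-1,3,11(13)-trien-12,6α-olide; 23 2-[(4R)-2,2-dimethyl-1,3-dioxolan-4-yl]prop-2-enoic acid
Product: 24 8α-{2-[(4R)-2,2-dimethyl-1,3-dioxolan-4-yl]prop-2-enoyloxy}elema-1,3,11(13)-trien-12,6α-olide
Conditions: PPh3, DIAD (premixed), toluene, 0 °C to rt
Reagents that add atoms: none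
Why: Mitsunobu esterification, in which SN2 displacement of the activated axial 8β-oxyphosphonium group by the carboxylate inverts C8 and places the ester in the equatorial 8α position.

**Step 17**
Reactants: 24 8α-{2-[(4R)-2,2-dimethyl-1,3-dioxolan-4-yl]prop-2-enoyloxy}elema-1,3,11(13)-trien-12,6α-olide
Product: 26 8α-{2-[(4R)-2,2-dimethyl-1,3-dioxolan-4-yl]prop-2-enoyloxy}-15-oxoelema-1,3,11(13)-trien-12,6α-olide, via 15-hydroxy compound 25 (not isolated)
Conditions: SeO2 (0.5 equiv), tBuOOH (3 equiv), CH2Cl2, rt; then MnO2, CH2Cl2, rt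
Reagents that add atoms: selenium dioxide (oxygen carrier), O=[Se]=O; tert-butyl hydroperoxide (terminal oxygen source), CC(C)(C)OO
Why: Allylic oxidation (ene reaction and [2,3]-shift with SeO2, then MnO2 oxidation of the allylic alcohol) should take place at the isopropenyl methyl group, the only electron-rich alkene with allylic hydrogens, since the vinyl group has none and the two acrylate-type alkenes are deactivated.

**Step 18**
Reactants: 26 8α-{2-[(4R)-2,2-dimethyl-1,3-dioxolan-4-yl]prop-2-enoyloxy}-15-oxoelema-1,3,11(13)-trien-12,6α-olide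
Product: 27 (3aR,4S,6S,7R,7aR)-6-ethenyl-6-methyl-3-methylidene-2-oxo-7-(3-oxoprop-1-en-2-yl)octahydro-1-benzofuran-4-yl (3R)-3,4-dihydroxy-2-methylidenebutanoate
Conditions: AcOH/H2O/THF (3:1:1), rt to 40 °C
Reagents that add atoms: none
Why: Acid-catalysed acetal hydrolysis under mild aqueous acetic acid should free the 3,4-diol without touching the ester, the lactone or the enal.

**Compound list**
1 | (E)-but-2-en-1-ol | C/C=C/CO | starting material
2 | [(2S,3S)-3-methyloxiran-2-yl]methanol | OC[C@@H]1O[C@H]1C | intermediate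
3 | (2R,3S)-2-(prop-1-en-2-yl)butane-1,3-diol | OC[C@@H](C(C)=C)[C@H](C)O | intermediate
4 | (2S,3R)-4-[(tert-butyldimethylsilyl)oxy]-3-(prop-1-en-2-yl)butan-2-ol | CC(C)(C)[Si](C)(C)OC[C@@H](C(C)=C)[C@H](C)O | intermediate
5 | (3R)-4-[(tert-butyldimethylsilyl)oxy]-3-(prop-1-en-2-yl)butan-2-one | CC(C)(C)[Si](C)(C)OC[C@@H](C(C)=C)C(C)=O | intermediate
6 | bromomagnesium (3RS,4R)-5-[(tert-butyldimethylsilyl)oxy]-3-methyl-4-(prop-1-en-2-yl)pent-1-en-3-olate | CC(C)(C)[Si](C)(C)OC[C@@H](C(C)=C)C(C)(C=C)O[Mg]Br | intermediate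
7 | methyl (3RS,4R)-5-[(tert-butyldimethylsilyl)oxy]-3-methyl-4-(prop-1-en-2-yl)pent-1-en-3-yl carbonate | CC(C)(C)[Si](C)(C)OC[C@@H](C(C)=C)C(C)(C=C)OC(=O)OC | intermediate
8 | methyl (3RS,4R)-5-hydroxy-3-methyl-4-(prop-1-en-2-yl)pent-1-en-3-yl carbonate | OC[C@@H](C(C)=C)C(C)(C=C)OC(=O)OC | intermediate
9 | methyl (3RS,4S)-3-methyl-5-oxo-4-(prop-1-en-2-yl)pent-1-en-3-yl carbonate | O=C[C@@H](C(C)=C)C(C)(C=C)OC(=O)OC | intermediate
10 | dimethyl 2-methylidenebutanedioate (dimethyl itaconate) | COC(=O)CC(=C)C(=O)OC | starting material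
11 | 3-(methoxycarbonyl)but-3-enoic acid | OC(=O)CC(=C)C(=O)OC | intermediate
12 | 1-tert-butyl 6-methyl 5-methylidene-3-oxohexanedioate | CC(C)(C)OC(=O)CC(=O)CC(=C)C(=O)OC | intermediate
13 | dilithium dianion of 12 (deprotonated at C2 and C4) | [Li+].[Li+].CC(C)(C)OC([O-])=CC([O-])=CC(=C)C(=O)OC | intermediate
14 | lithium enolate of tert-butyl 3-[2,3-trans-2-{4-[(methoxycarbonyl)oxy]-2,4-dimethylhexa-1,5-dien-3-yl}-4-methylidene-5-oxooxolan-3-yl]-3-oxopropanoate (H-5α/H-6β/H-7α; C10 epimers) | [Li+].CC(C)(C)OC(=O)C=C([O-])[C@H]1C(=C)C(=O)O[C@@H]1[C@@H](C(C)=C)C(C)(C=C)OC(=O)OC | intermediate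
15 | tert-butyl 3-[2,3-trans-2-{4-[(methoxycarbonyl)oxy]-2,4-dimethylhexa-1,5-dien-3-yl}-4-methylidene-5-oxooxolan-3-yl]-3-[(trimethylsilyl)oxy]prop-2-enoate (H-5α/H-6β/H-7α; C10 epimers) | CC(C)(C)OC(=O)C=C(O[Si](C)(C)C)[C@H]1C(=C)C(=O)O[C@@H]1[C@@H](C(C)=C)C(C)(C=C)OC(=O)OC | intermediate
16 | tert-butyl 8-oxoelema-1,3,11(13)-trien-12,6α-olide-9-carboxylate (H-5α/H-6β/H-7α/10β-methyl; C9 epimers or enol) | C=C[C@]1(C)C(C(=O)OC(C)(C)C)C(=O)[C@H]2C(=C)C(=O)O[C@@H]2[C@H]1C(C)=C | intermediate
17 | 8-oxoelema-1,3,11(13)-trien-12,6α-olide-9-carboxylic acid | C=C[C@]1(C)C(C(=O)O)C(=O)[C@H]2C(=C)C(=O)O[C@@H]2[C@H]1C(C)=C | intermediate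
18 | 8-oxoelema-1,3,11(13)-trien-12,6α-olide (H-5α/H-6β/H-7α/10β-methyl) | C=C[C@]1(C)CC(=O)[C@H]2C(=C)C(=O)O[C@@H]2[C@H]1C(C)=C | intermediate
19 | 8β-hydroxyelema-1,3,11(13)-trien-12,6α-olide | C=C[C@]1(C)C[C@@H](O)[C@H]2C(=C)C(=O)O[C@@H]2[C@H]1C(C)=C | intermediate
20 | (4S)-2,2-dimethyl-1,3-dioxolane-4-carbaldehyde | O=C[C@@H]1COC(C)(C)O1 | starting material
21 | (4R)-4-ethynyl-2,2-dimethyl-1,3-dioxolane | C#C[C@@H]1COC(C)(C)O1 | intermediate
22 | methyl 2-[(4R)-2,2-dimethyl-1,3-dioxolan-4-yl]prop-2-enoate | COC(=O)C(=C)[C@@H]1COC(C)(C)O1 | intermediate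
23 | 2-[(4R)-2,2-dimethyl-1,3-dioxolan-4-yl]prop-2-enoic acid | OC(=O)C(=C)[C@@H]1COC(C)(C)O1 | intermediate
24 | 8α-{2-[(4R)-2,2-dimethyl-1,3-dioxolan-4-yl]prop-2-enoyloxy}elema-1,3,11(13)-trien-12,6α-olide | C=C[C@]1(C)C[C@H](OC(=O)C(=C)[C@@H]3COC(C)(C)O3)[C@H]2C(=C)C(=O)O[C@@H]2[C@H]1C(C)=C | intermediate
25 | 8α-{2-[(4R)-2,2-dimethyl-1,3-dioxolan-4-yl]prop-2-enoyloxy}-15-hydroxyelema-1,3,11(13)-trien-12,6α-olide | C=C[C@]1(C)C[C@H](OC(=O)C(=C)[C@@H]3COC(C)(C)O3)[C@H]2C(=C)C(=O)O[C@@H]2[C@H]1C(=C)CO | intermediate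
26 | 8α-{2-[(4R)-2,2-dimethyl-1,3-dioxolan-4-yl]prop-2-enoyloxy}-15-oxoelema-1,3,11(13)-trien-12,6α-olide | C=C[C@]1(C)C[C@H](OC(=O)C(=C)[C@@H]3COC(C)(C)O3)[C@H]2C(=C)C(=O)O[C@@H]2[C@H]1C(=C)C=O | intermediate
27 | (3aR,4S,6S,7R,7aR)-6-ethenyl-6-methyl-3-methylidene-2-oxo-7-(3-oxoprop-1-en-2-yl)octahydro-1-benzofuran-4-yl (3R)-3,4-dihydroxy-2-methylidenebutanoate | C=C[C@]1(C)C[C@H](OC(=O)C(=C)[C@@H](O)CO)[C@H]2C(=C)C(=O)O[C@@H]2[C@H]1C(=C)C=O | target

**Step count and risks**
Total: 18 steps. Longest linear sequence: 13 steps (steps 1–7, 10–12, 16–18).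

Steps most likely to fail:

1. Step 10. The basic dianion may deprotonate C5 of aldehyde 9 and trigger β-elimination of the carbonate instead of adding to the carbonyl. The aldol addition may show poor Felkin or syn selectivity, so that cis-lactones are carried into the ring closure. The π-allyl complex may lose a β-hydrogen or be captured at oxygen.

2. Step 16. The activated axial alcohol may eliminate to the C7–C8 or C8–C9 alkene, the phosphine may add to the acrylic acid, or the lactone may migrate to the free 8β-hydroxyl. The fallback sets out from 19 and separates inversion from acylation. Mitsunobu reaction with the small, more acidic chloroacetic acid (PPh3, DIAD) gives the inverted 8α-chloroacetate F1. Thiourea and NaHCO3 cleave it to the 8α-alcohol F2. Yamaguchi esterification of F2 with 23 (2,4,6-trichlorobenzoyl chloride, Et3N, DMAP, toluene) comes back to the route at 24.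

3. Step 17. The ene oxidation may be slow or may stop at mixed oxidation levels, and prolonged exposure may attack other allylic positions or the acetonide. The fallback sets out from 24. Ene-type chlorination of the isopropenyl group with Ca(OCl)2 and solid CO2 in CH2Cl2/H2O at 0 °C gives the 15-chloride F3. Kornblum-type oxidation of F3 with N-methylmorpholine N-oxide and catalytic NaI in MeCN comes back to the route at 26.

Further compounds
F1 | step 16 | 8α-(chloroacetoxy)elema-1,3,11(13)-trien-12,6α-olide | C=C[C@]1(C)C[C@H](OC(=O)CCl)[C@H]2C(=C)C(=O)O[C@@H]2[C@H]1C(C)=C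
F2 | step 16 | 8α-hydroxyelema-1,3,11(13)-trien-12,6α-olide | C=C[C@]1(C)C[C@H](O)[C@H]2C(=C)C(=O)O[C@@H]2[C@H]1C(C)=C
F3 | step 17 | 8α-{2-[(4R)-2,2-dimethyl-1,3-dioxolan-4-yl]prop-2-enoyloxy}-15-chloroelema-1,3,11(13)-trien-12,6α-olide | C=C[C@]1(C)C[C@H](OC(=O)C(=C)[C@@H]3COC(C)(C)O3)[C@H]2C(=C)C(=O)O[C@@H]2[C@H]1C(=C)CCl
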